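**Retrosynthetic overview**

1. The target is cut at the ring A ketone: Friedel–Crafts acylation of the last free carbon of ring A with (R)-2-methylbutanoyl chloride (stereocentre from the chiral pool), after hydrogenolysis of a ring A tris(benzyl ether).
2. Rings B and C come from one twofold Claisen closure (C5'–C6' in each ring) of two triketo ester chains hung on ring A. The strategy rests on this feature: in rings B and C the methoxy group on C4' lies between the C3' methyl and the C5' acyl group, ortho to the acyl, where a phenol cannot be methylated selectively. C4' therefore enters as a methyl enol ether.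
3. The terminal acyl groups (isobutyryl first, then acetyl) are put on by γ-acylation of the chain dianions with Weinreb amides, only after C1' carries the ring A methylene. A free chain with C1'H2 and a free acyl ketone would fold by aldol condensation to a resorcylate.
4. Each chain is attached by Knoevenagel condensation and conjugate reduction of one β-keto ester (made from methyl 2-methyl-3-oxobutanoate through its methyl enol ether) on a formyl group of 2,4,6-tris(benzyloxy)isophthalaldehyde, one formyl group after the other.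
5. Ring order: ring A is bought as phloroglucinol; rings B and C are formed together in the key step.

Key step: step 13

Locants: in each outer ring C1' bears the bridging CH2, C2' OH, C3' CH3, C4' OCH3, C5' the acyl group and C6' OH. The same locants are used for the open chains (C6' is the ester carbon).

Assumption: N-methoxy-N-methylacetamide and (R)-2-methylbutanoic acid are bought. The enol ether geometry (drawn E as far as 18) and the C1' centres of the open chains are not controlled, because step 13 erases both; 10–12 and 15–20 are used as stereoisomer mixtures.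

**Route**

Step 1
Reactants: 1 phloroglucinol
Product: 2 1,3,5-tris(benzyloxy)benzene
Conditions: BnBr (3.6 equiv), K2CO3 (4.5 equiv), DMF, 25 → 60 °C
Reagents that add atoms: benzyl bromide, BrCc1ccccc1
Why: Williamson ether synthesis in a dipolar aprotic solvent favours O- over C-benzylation of the phenoxides, and the crystalline tris(ether) should be separable from C-benzylated material.

Step 2
Reactants: 2 1,3,5-tris(benzyloxy)benzene
Product: 3 2,4,6-tris(benzyloxy)benzaldehyde
Conditions: POCl3 (1.3 equiv), DMF, 0 → 25 °C; then H2O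
Reagents that add atoms: N,N-dimethylformamide, CN(C)C=O; water, O
Why: Vilsmeier–Haack formylation of a 1,3,5-trialkoxybenzene should stop at the mono-aldehyde, because the aryl iminium salt formed first is deactivated toward a second attack.

Step 3
Reactants: 3 2,4,6-tris(benzyloxy)benzaldehyde
Product: 4 2,4,6-tris(benzyloxy)benzene-1,3-dicarbaldehyde
Conditions: POCl3 (4 equiv), DMF, 70 °C; then H2O
Reagents that add atoms: N,N-dimethylformamide, CN(C)C=O; water, O
Why: In a second Vilsmeier–Haack formylation the neutral aldehyde still has two alkoxy groups ortho and one para to each free carbon, so excess reagent at higher temperature should enter one of the two equivalent positions, after which the ring with two formyl groups is inert.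

Step 4
Reactants: 5 methyl 2-methyl-3-oxobutanoate
Product: 6 methyl (2E)-3-methoxy-2-methylbut-2-enoate
Conditions: HC(OMe)3, MeOH, H2SO4 (cat.), 25 °C; then distillation from TsOH (cat.)
Reagents that add atoms: trimethyl orthoformate, COC(OC)OC
Why: Acid-catalysed ketalisation with the orthoformate and loss of methanol on distillation should give the β-methoxy enoate, mainly as the E isomer with the ester cis to the C3 methyl group, which fixes the oxygen that later becomes the ring methyl ether.

Step 5
Reactants: 6 methyl (2E)-3-methoxy-2-methylbut-2-enoate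
Product: 7 (2E)-3-methoxy-2-methylbut-2-enoic acid
Conditions: KOH, MeOH/H2O, 70 °C; then 1 M HCl to pH 3, 0 °C
Reagents that add atoms: potassium hydroxide, [K+].[OH-]
Why: Saponification of the vinylogous carbonate ester; the enol ether is stable to base and should survive a brief, cold acidification.

Step 6
Reactants: 7 (2E)-3-methoxy-2-methylbut-2-enoic acid
Product: 9 methyl (4E)-5-methoxy-4-methyl-3-oxohex-4-enoate, via acyl imidazolide 8 (not isolated)
Conditions: CDI, THF, 25 °C; then KO2CCH2CO2Me, MgCl2, Et3N, MeCN, 25 → 45 °C; 1 M HCl work-up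
Reagents that add atoms: 1,1'-carbonyldiimidazole, O=C(n1ccnc1)n1ccnc1 (in 8); potassium methyl malonate, [K+].[O-]C(=O)CC(=O)OC
Why: Masamune–Brooks homologation, in which the acyl imidazolide C-acylates the magnesium enolate of the malonate half ester and decarboxylation gives the β-keto ester under nearly neutral conditions that leave the enol ether intact.

Step 7
Reactants: 4 2,4,6-tris(benzyloxy)benzene-1,3-dicarbaldehyde; 9 methyl (4E)-5-methoxy-4-methyl-3-oxohex-4-enoate
Product: 11 methyl (4E)-2-{[2,4,6-tris(benzyloxy)-3-formylphenyl]methyl}-5-methoxy-4-methyl-3-oxohex-4-enoate, via alkylidene keto ester 10 (not isolated)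
Conditions: 4 (3 equiv), piperidine (0.2 equiv), AcOH (0.2 equiv), PhMe, 4 Å molecular sieves, 70 °C; then Hantzsch ester (1.2 equiv), 70 °C
Reagents that add atoms: none
Why: Knoevenagel condensation of the only active methylene group of 9 with one formyl group, then conjugate transfer hydrogenation of the doubly activated alkylidene by the Hantzsch ester, which leaves the second aldehyde alone; 4 in threefold excess should hold the reaction at the mono stage and is recovered.

Step 8
Reactants: 11 methyl (4E)-2-{[2,4,6-tris(benzyloxy)-3-formylphenyl]methyl}-5-methoxy-4-methyl-3-oxohex-4-enoate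
Product: 12 methyl (4E)-2-{[2,4,6-tris(benzyloxy)-3-(dimethoxymethyl)phenyl]methyl}-5-methoxy-4-methyl-3-oxohex-4-enoate
Conditions: HC(OMe)3, MeOH, PPTS (cat.), 25 °C; Et3N quench
Reagents that add atoms: trimethyl orthoformate, COC(OC)OC
Why: Acid-catalysed acetalisation masks the remaining aldehyde against the carbanion of step 10, while the vinylogous ester ketone of the chain should not form a ketal.

Step 9
Reactants: 13 isobutyryl chloride
Product: 14 N-methoxy-N,2-dimethylpropanamide
Conditions: MeNHOMe·HCl, K2CO3, H2O/CH2Cl2, 0 → 25 °C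
Reagents that add atoms: N,O-dimethylhydroxylamine hydrochloride, CNOC.Cl
Why: Schotten–Baumann N-acylation of N,O-dimethylhydroxylamine gives the Weinreb amide.

Step 10
Reactants: 12 methyl (4E)-2-{[2,4,6-tris(benzyloxy)-3-(dimethoxymethyl)phenyl]methyl}-5-methoxy-4-methyl-3-oxohex-4-enoate; 14 N-methoxy-N,2-dimethylpropanamide
Product: 16 methyl 2-{[2,4,6-tris(benzyloxy)-3-formylphenyl]methyl}-5-methoxy-4,8-dimethyl-3,7-dioxonon-4-enoate, via keto acetal 15 (not isolated)
Conditions: LiN(iPr)2 (LDA, 2.2 equiv), THF, −78 → −30 °C; 14 (1.2 equiv), −78 °C; then 0.5 M HCl, THF, 0 °C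
Reagents that add atoms: water, O
Why: γ-Acylation of a β-keto ester dianion (polycarbonyl polyanion chemistry): the first equivalent of base forms the C1' enolate, the second removes a proton of the vinylogous methyl group on C4', and this terminal, least stabilised carbanion adds to the Weinreb amide, whose chelated tetrahedral adduct prevents over-addition; the acid work-up releases the ketone and hydrolyses the very labile electron-rich aryl acetal, and because C1' already bears its benzylic substituent the new triketo ester cannot aromatise by aldol condensation.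

Step 11
Reactants: 16 methyl 2-{[2,4,6-tris(benzyloxy)-3-formylphenyl]methyl}-5-methoxy-4,8-dimethyl-3,7-dioxonon-4-enoate; 9 methyl (4E)-5-methoxy-4-methyl-3-oxohex-4-enoate
Product: 18 methyl 2-{[2,4,6-tris(benzyloxy)-3-[(4E)-5-methoxy-2-(methoxycarbonyl)-4-methyl-3-oxohex-4-en-1-yl]phenyl]methyl}-5-methoxy-4,8-dimethyl-3,7-dioxonon-4-enoate, via alkylidene keto ester 17 (not isolated)
Conditions: 9 (1.3 equiv), piperidine (0.2 equiv), AcOH (0.2 equiv), PhMe, 4 Å molecular sieves, 60 °C; then Hantzsch ester (1.2 equiv), 60 °C
Reagents that add atoms: none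
Why: Second Knoevenagel condensation and Hantzsch ester conjugate reduction as in step 7; the chain already present has a tertiary C1', no CH2 as acidic as C2 of 9 and a hindered isopropyl ketone that resists enamine formation, so it should pass unchanged.

Step 12
Reactants: 18 methyl 2-{[2,4,6-tris(benzyloxy)-3-[(4E)-5-methoxy-2-(methoxycarbonyl)-4-methyl-3-oxohex-4-en-1-yl]phenyl]methyl}-5-methoxy-4,8-dimethyl-3,7-dioxonon-4-enoate; 19 N-methoxy-N-methylacetamide
Product: 20 methyl 2-{[2,4,6-tris(benzyloxy)-3-[5-methoxy-2-(methoxycarbonyl)-4-methyl-3,7-dioxooct-4-en-1-yl]phenyl]methyl}-5-methoxy-4,8-dimethyl-3,7-dioxonon-4-enoate (the bis(triketo ester) precursor)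
Conditions: LiN(iPr)2 (4.3 equiv), THF, −78 → −30 °C; 19 (1.1 equiv), −78 °C; AcOH, −78 °C
Reagents that add atoms: none
Why: Polyanion γ-acylation as in step 10: four equivalents of base give the C1' enolates of both chains, the C5' ketone enolate of the finished chain and the γ-carbanion of the new chain, and only the last, by far the most basic site, should add to the Weinreb amide at −78 °C; the isopropyl ketone of the finished chain has no second accessible α-position, which is why that chain was completed first.

Step 13
Reactants: 20 the bis(triketo ester) precursor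
Product: 21 1-[3-({2,4,6-tris(benzyloxy)-3-[(2,6-dihydroxy-4-methoxy-3-methyl-5-(2-methylpropanoyl)phenyl)methyl]phenyl}methyl)-2,4-dihydroxy-6-methoxy-5-methylphenyl]ethan-1-one
Conditions: NaOMe (10 equiv), MeOH (0.01 M), Ar, 65 °C; then 1 M HCl, 0 °C
Reagents that add atoms: none
Why: Methoxide deprotonates both chains reversibly at C1' and C5'; the C5' enolate, stabilised by the acyl ketone and, through the C4'=C3' enol ether, by the C2' ketone, adds to the ester carbonyl C6', methoxide leaves, and the cyclohexadienone enolises to the arene and is held as its phenoxide, which should make each closure irreversible. The closest known reaction type is the alkoxide- or Mg(OMe)2-mediated Claisen (Dieckmann-type) cyclisation of 3,5,7-triketo esters to acylphloroglucinols; here one carbonyl of each chain is carried as its methyl enol ether. Ring B and ring C each close in a 6-(enolexo)-exo-trig mode by formation of the C5'–C6' bond. No stereocentre is formed: the C1' centres and the enol ether geometry of 20 disappear on aromatisation, and the geometry is no obstacle because the C5' dienolate rotates about C3'–C4'. The selectivity needed is Claisen closure from C5' over aldol closure from C1' onto the acyl ketone; the benzylic substituent on C1' secures it, since the aldol adduct is a crowded tertiary alkoxide beside a quaternary carbon that cannot dehydrate across C1' and reverts by retro-aldol, whereas only the Claisen adduct can aromatise. Because the C4' oxygen is already methylated, each ring should emerge with its methoxy group beside the acyl group without any phenol methylation.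

Step 14
Reactants: 21 the tris(benzyl ether) from step 13
Product: 22 1-[3-({2,4,6-trihydroxy-3-[(2,6-dihydroxy-4-methoxy-3-methyl-5-(2-methylpropanoyl)phenyl)methyl]phenyl}methyl)-2,4-dihydroxy-6-methoxy-5-methylphenyl]ethan-1-one
Conditions: H2 (1 atm), 10% Pd/C, EtOAc/MeOH, 25 °C
Reagents that add atoms: none
Why: Hydrogenolysis of the three benzyl aryl ethers; the chelated aryl ketones, the aryl methyl ethers and the diarylmethane links should be stable at 1 atm and room temperature.

Step 15
Reactants: 23 (R)-2-methylbutanoic acid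
Product: 24 (R)-2-methylbutanoyl chloride
Conditions: (COCl)2, DMF (cat.), CH2Cl2, 0 → 25 °C; used crude
Reagents that add atoms: oxalyl chloride, ClC(=O)C(=O)Cl
Why: Acid chloride formation through the Vilsmeier-type chloroiminium catalyst needs no base, so the α-stereocentre taken from the chiral pool should keep its R configuration.

Step 16
Reactants: 22 the heptaphenol from step 14; 24 (R)-2-methylbutanoyl chloride
Product: 25 (2R)-1-{3-[(3-acetyl-2,6-dihydroxy-4-methoxy-5-methylphenyl)methyl]-5-{[2,6-dihydroxy-4-methoxy-3-methyl-5-(2-methylpropanoyl)phenyl]methyl}-2,4,6-trihydroxyphenyl}-2-methylbutan-1-one (target)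
Conditions: 24 (1.2 equiv), AlCl3 (8 equiv), PhNO2/CH2Cl2, 0 → 25 °C; then 1 M HCl, 0 °C
Reagents that add atoms: none
Why: Friedel–Crafts C-acylation at the only aromatic C–H of the molecule, on ring A between two hydroxyl groups (rings B and C are fully substituted, and any aryl ester formed first should rearrange there by Fries migration); the R stereocentre is carried in from 24, and low temperature and short reaction time are chosen to avoid enolisation of the acyl chloride–AlCl3 complex.

**Compound list**

1 | phloroglucinol | Oc1cc(O)cc(O)c1 | starting material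
2 | 1,3,5-tris(benzyloxy)benzene | c1ccc(COc2cc(OCc3ccccc3)cc(OCc3ccccc3)c2)cc1 | intermediate
3 | 2,4,6-tris(benzyloxy)benzaldehyde | O=Cc1c(OCc2ccccc2)cc(OCc2ccccc2)cc1OCc1ccccc1 | intermediate
4 | 2,4,6-tris(benzyloxy)benzene-1,3-dicarbaldehyde | O=Cc1c(OCc2ccccc2)cc(OCc2ccccc2)c(C=O)c1OCc1ccccc1 | intermediate
5 | methyl 2-methyl-3-oxobutanoate | COC(=O)C(C)C(C)=O | starting material
6 | methyl (2E)-3-methoxy-2-methylbut-2-enoate | COC(=O)/C(C)=C(\C)OC | intermediate
7 | (2E)-3-methoxy-2-methylbut-2-enoic acid | OC(=O)/C(C)=C(\C)OC | intermediate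
8 | (2E)-1-(imidazol-1-yl)-3-methoxy-2-methylbut-2-en-1-one (acyl imidazolide, formed in the flask) | O=C(/C(C)=C(\C)OC)n1ccnc1 | intermediate
9 | methyl (4E)-5-methoxy-4-methyl-3-oxohex-4-enoate | COC(=O)CC(=O)/C(C)=C(\C)OC | intermediate
10 | methyl (4E)-2-{[2,4,6-tris(benzyloxy)-3-formylphenyl]methylidene}-5-methoxy-4-methyl-3-oxohex-4-enoate (alkylidene geometry not defined, formed in the flask) | COC(=O)C(=Cc1c(OCc2ccccc2)cc(OCc2ccccc2)c(C=O)c1OCc1ccccc1)C(=O)/C(C)=C(\C)OC | intermediate
11 | methyl (4E)-2-{[2,4,6-tris(benzyloxy)-3-formylphenyl]methyl}-5-methoxy-4-methyl-3-oxohex-4-enoate (racemic) | COC(=O)C(Cc1c(OCc2ccccc2)cc(OCc2ccccc2)c(C=O)c1OCc1ccccc1)C(=O)/C(C)=C(\C)OC | intermediate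
12 | methyl (4E)-2-{[2,4,6-tris(benzyloxy)-3-(dimethoxymethyl)phenyl]methyl}-5-methoxy-4-methyl-3-oxohex-4-enoate (racemic) | COC(=O)C(Cc1c(OCc2ccccc2)cc(OCc2ccccc2)c(C(OC)OC)c1OCc1ccccc1)C(=O)/C(C)=C(\C)OC | intermediate
13 | isobutyryl chloride | CC(C)C(=O)Cl | starting material
14 | N-methoxy-N,2-dimethylpropanamide | CC(C)C(=O)N(C)OC | intermediate
15 | methyl 2-{[2,4,6-tris(benzyloxy)-3-(dimethoxymethyl)phenyl]methyl}-5-methoxy-4,8-dimethyl-3,7-dioxonon-4-enoate (stereoisomer mixture, formed in the flask) | COC(=O)C(Cc1c(OCc2ccccc2)cc(OCc2ccccc2)c(C(OC)OC)c1OCc1ccccc1)C(=O)C(C)=C(OC)CC(=O)C(C)C | intermediate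
16 | methyl 2-{[2,4,6-tris(benzyloxy)-3-formylphenyl]methyl}-5-methoxy-4,8-dimethyl-3,7-dioxonon-4-enoate (stereoisomer mixture) | COC(=O)C(Cc1c(OCc2ccccc2)cc(OCc2ccccc2)c(C=O)c1OCc1ccccc1)C(=O)C(C)=C(OC)CC(=O)C(C)C | intermediate
17 | alkylidene keto ester from 16 and 9 (stereoisomer mixture, formed in the flask) | COC(=O)C(=Cc1c(OCc2ccccc2)cc(OCc2ccccc2)c(CC(C(=O)OC)C(=O)C(C)=C(OC)CC(=O)C(C)C)c1OCc1ccccc1)C(=O)/C(C)=C(\C)OC | intermediate
18 | methyl 2-{[2,4,6-tris(benzyloxy)-3-[(4E)-5-methoxy-2-(methoxycarbonyl)-4-methyl-3-oxohex-4-en-1-yl]phenyl]methyl}-5-methoxy-4,8-dimethyl-3,7-dioxonon-4-enoate (stereoisomer mixture) | COC(=O)C(Cc1c(OCc2ccccc2)cc(OCc2ccccc2)c(CC(C(=O)OC)C(=O)C(C)=C(OC)CC(=O)C(C)C)c1OCc1ccccc1)C(=O)/C(C)=C(\C)OC | intermediate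
19 | N-methoxy-N-methylacetamide | CC(=O)N(C)OC | starting material
20 | methyl 2-{[2,4,6-tris(benzyloxy)-3-[5-methoxy-2-(methoxycarbonyl)-4-methyl-3,7-dioxooct-4-en-1-yl]phenyl]methyl}-5-methoxy-4,8-dimethyl-3,7-dioxonon-4-enoate (stereoisomer mixture) | COC(=O)C(Cc1c(OCc2ccccc2)cc(OCc2ccccc2)c(CC(C(=O)OC)C(=O)C(C)=C(OC)CC(=O)C(C)C)c1OCc1ccccc1)C(=O)C(C)=C(OC)CC(C)=O | intermediate
21 | 1-[3-({2,4,6-tris(benzyloxy)-3-[(2,6-dihydroxy-4-methoxy-3-methyl-5-(2-methylpropanoyl)phenyl)methyl]phenyl}methyl)-2,4-dihydroxy-6-methoxy-5-methylphenyl]ethan-1-one | CC(=O)c1c(O)c(Cc2c(OCc3ccccc3)cc(OCc3ccccc3)c(Cc3c(O)c(C)c(OC)c(C(=O)C(C)C)c3O)c2OCc2ccccc2)c(O)c(C)c1OC | intermediate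
22 | 1-[3-({2,4,6-trihydroxy-3-[(2,6-dihydroxy-4-methoxy-3-methyl-5-(2-methylpropanoyl)phenyl)methyl]phenyl}methyl)-2,4-dihydroxy-6-methoxy-5-methylphenyl]ethan-1-one | CC(=O)c1c(O)c(Cc2c(O)cc(O)c(Cc3c(O)c(C)c(OC)c(C(=O)C(C)C)c3O)c2O)c(O)c(C)c1OC | intermediate
23 | (R)-2-methylbutanoic acid | CC[C@@H](C)C(=O)O | starting material
24 | (R)-2-methylbutanoyl chloride | CC[C@@H](C)C(=O)Cl | intermediate
25 | (2R)-1-{3-[(3-acetyl-2,6-dihydroxy-4-methoxy-5-methylphenyl)methyl]-5-{[2,6-dihydroxy-4-methoxy-3-methyl-5-(2-methylpropanoyl)phenyl]methyl}-2,4,6-trihydroxyphenyl}-2-methylbutan-1-one | CC[C@@H](C)C(=O)c1c(O)c(Cc2c(O)c(C)c(OC)c(C(C)=O)c2O)c(O)c(Cc2c(O)c(C)c(OC)c(C(=O)C(C)C)c2O)c1O | target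

**Summary**

Total step count: 16.
Longest linear sequence: 11 steps (5 → 25 through steps 4, 5, 6, 7, 8, 10, 11, 12, 13, 14 and 16; the path from 1 is equally long).

**Steps most likely to fail**

1. Step 13 (twofold Claisen closure). With two open chains in one molecule, condensation between the chains and methoxide-induced retro-Claisen cleavage at C1'–C2' may outrun the second ring closure, and partial conversion would leave mixtures of singly and doubly closed material.
   Fallback: the rings are closed one at a time; it sets out from 16 and comes back at 21. NaOMe in MeOH at high dilution closes ring C on the single chain of 16 and gives the formyl diarylmethane F1. Knoevenagel condensation of F1 with 9 gives the alkylidene keto ester F2, which the Hantzsch ester reduces in the same flask to the keto ester F3. LiN(iPr)2 (4.3 equiv, for two phenoxides, the C1' enolate and the γ-carbanion) and 19 then give the triketo ester F4, whose single chain is closed with NaOMe in MeOH to 21.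

2. Step 12 (γ-acylation beside the finished chain). The Weinreb amide may add too slowly to the γ-carbanion at −78 °C, so that proton transfer to it, acylation at the C5' ketone enolate of the finished chain, or premature cyclisation of the polyanion on warming takes over.
   Fallback: the acetyl carbon is brought in at the alcohol oxidation state; it sets out from 18 and comes back at 20. The tetraanion of 18 is treated at −78 °C with acetaldehyde, which reacts at once with the γ-carbanion, to give the secondary alcohol F5. Dess–Martin periodinane (NaHCO3, CH2Cl2) oxidises F5 to 20.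

3. Step 16 (Friedel–Crafts acylation). Enolisation or ketene formation from the acyl chloride–AlCl3 complex may erode the R stereocentre, AlCl3 may cleave the methyl ethers ortho to the ketones, and the acid may scramble the diarylmethane links.
   Fallback: a Houben–Hoesch acylation with a nitrile in place of the acylium ion; it sets out from 24 (and 22) and comes back at 25. NH3 converts 24 into (R)-2-methylbutanamide F6, and TFAA/pyridine dehydrates this to (R)-2-methylbutanenitrile F7. Reaction of 22 with F7 (ZnCl2, HCl gas, Et2O, 0 °C) should give the ketiminium chloride F8, which is hydrolysed with water at the lowest sufficient temperature to 25.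

**Further compounds**

F1 | step 13 | 2,4,6-tris(benzyloxy)-3-{[2,6-dihydroxy-4-methoxy-3-methyl-5-(2-methylpropanoyl)phenyl]methyl}benzaldehyde | CC(C)C(=O)c1c(O)c(Cc2c(OCc3ccccc3)cc(OCc3ccccc3)c(C=O)c2OCc2ccccc2)c(O)c(C)c1OC
F2 | step 13 | alkylidene keto ester from F1 and 9 | COC(=O)C(=Cc1c(OCc2ccccc2)cc(OCc2ccccc2)c(Cc2c(O)c(C)c(OC)c(C(=O)C(C)C)c2O)c1OCc1ccccc1)C(=O)/C(C)=C(\C)OC
F3 | step 13 | methyl (4E)-2-{[2,4,6-tris(benzyloxy)-3-{[2,6-dihydroxy-4-methoxy-3-methyl-5-(2-methylpropanoyl)phenyl]methyl}phenyl]methyl}-5-methoxy-4-methyl-3-oxohex-4-enoate | COC(=O)C(Cc1c(OCc2ccccc2)cc(OCc2ccccc2)c(Cc2c(O)c(C)c(OC)c(C(=O)C(C)C)c2O)c1OCc1ccccc1)C(=O)/C(C)=C(\C)OC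
F4 | step 13 | methyl 2-{[2,4,6-tris(benzyloxy)-3-{[2,6-dihydroxy-4-methoxy-3-methyl-5-(2-methylpropanoyl)phenyl]methyl}phenyl]methyl}-5-methoxy-4-methyl-3,7-dioxooct-4-enoate | COC(=O)C(Cc1c(OCc2ccccc2)cc(OCc2ccccc2)c(Cc2c(O)c(C)c(OC)c(C(=O)C(C)C)c2O)c1OCc1ccccc1)C(=O)C(C)=C(OC)CC(C)=O
F5 | step 12 | 7-hydroxy analogue of 20 (secondary alcohol in place of the acetyl ketone, stereoisomer mixture) | COC(=O)C(Cc1c(OCc2ccccc2)cc(OCc2ccccc2)c(CC(C(=O)OC)C(=O)C(C)=C(OC)CC(=O)C(C)C)c1OCc1ccccc1)C(=O)C(C)=C(OC)CC(C)O
F6 | step 16 | (R)-2-methylbutanamide | CC[C@@H](C)C(N)=O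
F7 | step 16 | (R)-2-methylbutanenitrile | CC[C@@H](C)C#N
F8 | step 16 | ketiminium chloride of 25 (C=NH2+ in place of the ring A ketone C=O) | CC[C@@H](C)C(=[NH2+])c1c(O)c(Cc2c(O)c(C)c(OC)c(C(C)=O)c2O)c(O)c(Cc2c(O)c(C)c(OC)c(C(=O)C(C)C)c2O)c1O.[Cl-]
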